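The constants were hidden, so I set the exchange equilibrium constant to one, the even case, as the zero of my scale.

| flask | starting complex | incoming ligand | remark | time |
|---|---|---|---|---|
| dawn | 1 M | 1 equiv | the very flask that is asked about, followed so far |  |
| autumn | 0.67 M | 1 equiv | run made earlier |  |
| flask | 1.0 M | 1.00 equiv |  | 15 h |

dawn run (percent of the starting complex charged)

| time / min | complex with one exchanged / % | starting complex / % |
|---|---|---|
| 8.00 | 12 | 75 |
| 20.0 | 22 | 56 |
| 40.0 | 24 | 44 |
| 60.0 | 24 | 36 |
| 80.0 | 24 | 32 |
| 120 | 21 | 34 |

autumn run (percent of the starting complex charged)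

| time / h | complex with one exchanged / % | starting complex / % |
|---|---|---|
| 2.50 | 19 | 31 |
| 5.00 | 13 | 24 |
| 8.00 | 10 | 22 |
| 10.0 | 8 | 22 |
| 12.0 | 9 | 17 |
| 15.0 | 4 | 21 |

(each reading ± 2 percentage points)

- equivalents of incoming ligand to starting complex, everything else as given, that leave most complex with one exchanged at 15 h
- the amount of complex with one exchanged then, in percent of the starting complex charged
- the amount of complex with one exchanged with the amounts as given

The autumn tail looked contradictory. From 10.0 h on, starting complex (M) stood near 20.0% and complex with one exchanged (A) near 7.00%. M had stopped, as if incoming ligand (X) were gone, yet a one-for-one exchange that leaves 20.0% of M leaves as much X.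

I reckoned with M + X ⇌ L + A, where L is leaving ligand. In the even case [A]/[M] = [X]/[L], and with equal charges [X] + [L] is the charge.

ρ = [A]/[M] = 0.350

X left = ρ/(one + ρ) = 25.9%

This ρ, the exchange ratio of the tail, cleared it up: by my reckoning the autumn run stopped with X present, a balance under thermodynamic control. For the flask I assumed that ρ and M carry over from the autumn run, so [A] = ρ[M] gave 7.00%, which is simply the A of the autumn tail.

The forecast gave 5% (3% to 8%), lower than mine, and 7.5% at 0.8 equiv, since less ligand “avoids residual ligand eating the product”.

The flask gave 7.69%, and at best 9.15% at 2.35 equiv.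

    starting complex + incoming ligand ⇌ leaving ligand + complex with one exchanged (K = 1.00, k = 0.0181 L mol⁻¹ min⁻¹)
    complex with one exchanged + incoming ligand ⇌ leaving ligand + complex with two exchanged (K = 0.180, k = 5.74 × 10⁻⁴ L mol⁻¹ min⁻¹)
    complex with two exchanged + incoming ligand ⇌ leaving ligand + complex with three exchanged (K = 0.930, k = 0.00164 L mol⁻¹ min⁻¹)
    complex with three exchanged + incoming ligand ⇌ leaving ligand + complex with four exchanged (K = 0.240, k = 0.0122 L mol⁻¹ min⁻¹)
    crystals ⇌ complex with one exchanged, rate k5*(cs5 - [complex with one exchanged]) while solid is left; crystals form when [complex with one exchanged] > cs5 (solubility = 0.350 M, k = 3.68 min⁻¹)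
    complex with one exchanged ⇌ isomer of the product (K = 8.28, k = 0.0124 min⁻¹)
    starting complex ⇌ dormant form (K = 0.569, k = 0.0189 min⁻¹)

In the flask after 15.0 h, [A]/[M] was 0.398 and [X]/[L] 0.410, beside my ρ of 0.350, and 29% of the ligand remained against my 25.9%. The neighbour with 0.400 equiv had a ratio below ρ, and its [X]/[L] times its 40.7% of M gives 4.10% against the 3.97% found. Without the isomerisation of A to the isomer of the product, the flask gives 38.3% rather than 7.69%.

The runs come from a simulation from invented constants; noise was put on by code.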